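**Retrosynthetic overview**

1. Target 20 comes from its bis-silyl ether 19 by fluoride; the furan is the only ring to be built.
2. The strategy rests on the furan: O1 is bonded to C2 (aryl) and C5, and the side chain sits on C4. The ring is therefore the twice-dehydrated hemiketal of aryl ketone 16, which carries a hydroxyl and a CH2O group on its β-carbon, and 16 is the N–O-opened form of the 3-aryl-5,5-disubstituted 2-isoxazoline 14.
3. 14 is disconnected by a (3+2) cycloaddition into nitrile oxide 13 (from hydroximoyl chloride 4, three steps from 2,5-dihydroxybenzaldehyde) and the 1,1-disubstituted alkene 12. This forms the future furan C2–C3 bond and the C4–O bond.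
4. 12 comes from the (R)-homoallylic alcohol 10 by acylation and cross-metathesis. 10 comes from asymmetric allylboration of 2-(silyloxymethyl)acrolein 8, made from 2-methylenepropane-1,3-diol; the single stereocentre is set here.
5. Ring order: isoxazoline (step 9), then furan (step 11).

Key step: step 9

Remark: the quaternary carbon created in step 9 is formed as both epimers and is erased in step 11, so the SMILES of 14 to 18 leave it undefined. The carbinol centre is R in every compound from 9 onwards. (+)-Ipc2B(allyl) is taken as the commercial pentane solution.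

**Route**

Step 1
Reactants: 1 2,5-dihydroxybenzaldehyde
Product: 2 2,5-bis(tert-butyldimethylsilyloxy)benzaldehyde
Conditions: TBSCl (2.4 equiv), imidazole, DMF, rt
Reagents that add atoms: tert-butyldimethylsilyl chloride (TBSCl), CC(C)(C)[Si](C)(C)Cl
Why: Imidazole-promoted O-silylation should cap both phenols, including the hydrogen-bonded ortho one, and leave the aldehyde untouched.

Step 2
Reactants: 2 2,5-bis(tert-butyldimethylsilyloxy)benzaldehyde
Product: 3 (E)-2,5-bis(tert-butyldimethylsilyloxy)benzaldehyde oxime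
Conditions: NH2OH·HCl, pyridine, EtOH, rt
Reagents that add atoms: hydroxylamine hydrochloride, NO.Cl
Why: Oxime condensation under pyridine buffering should give the thermodynamically preferred E-aldoxime without cleaving the aryl silyl ethers.

Step 3
Reactants: 3 (E)-2,5-bis(tert-butyldimethylsilyloxy)benzaldehyde oxime
Product: 4 (Z)-2,5-bis(tert-butyldimethylsilyloxy)-N-hydroxybenzimidoyl chloride
Conditions: NCS (1.05 equiv), DMF, rt; used crude
Reagents that add atoms: N-chlorosuccinimide, O=C1CCC(=O)N1Cl
Why: Chlorination of the aldoxime C–H with N-chlorosuccinimide in DMF is the standard hydroximoyl chloride synthesis, and these mild conditions should favour the oxime carbon over the silyloxy-substituted ring.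

Step 4
Reactants: 5 2-methylenepropane-1,3-diol
Product: 7 2-[(triethylsilyloxy)methyl]prop-2-en-1-ol, via monosodium alkoxide 6 (not isolated)
Conditions: NaH (1.0 equiv), THF, 0 °C to rt; then TESCl (1.0 equiv)
Reagents that add atoms: chlorotriethylsilane (TESCl), CC[Si](Cl)(CC)CC
Why: Monosilylation of a symmetric diol through its sparingly soluble monosodium alkoxide should stop cleanly after one silyl group.

Step 5
Reactants: 7 2-[(triethylsilyloxy)methyl]prop-2-en-1-ol
Product: 8 2-[(triethylsilyloxy)methyl]prop-2-enal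
Conditions: MnO2 (excess), CH2Cl2, rt; used at once
Reagents that add atoms: none
Why: Allylic oxidation with MnO2 is neutral, stops at the enal and should leave the triethylsilyl ether intact.

Step 6
Reactants: 8 2-[(triethylsilyloxy)methyl]prop-2-enal
Product: 10 (R)-2-[(triethylsilyloxy)methyl]hexa-1,5-dien-3-ol, via borinate ester 9 (not isolated)
Conditions: (+)-Ipc2B(allyl) (1 M in pentane), Et2O, −78 °C; then NaBO3·4H2O, THF/H2O, rt
Reagents that add atoms: (+)-B-allyldiisopinocampheylborane, C=CCB([C@H]1C[C@H]2C[C@@H]([C@@H]1C)C2(C)C)[C@H]1C[C@H]2C[C@@H]([C@@H]1C)C2(C)C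
Why: Brown allylboration through a chair Zimmerman–Traxler transition state, in which the (−)-α-pinene-derived isopinocampheyl groups of the (+)-reagent send the allyl group to the re face of the aldehyde and so set the carbinol centre as R (priorities O > alkenyl carbon > allyl CH2), while the perborate work-up frees the alcohol without hydrolysing the silyl ether.

Step 7
Reactants: 10 (R)-2-[(triethylsilyloxy)methyl]hexa-1,5-dien-3-ol
Product: 11 (R)-2-[(triethylsilyloxy)methyl]hexa-1,5-dien-3-yl 3-methylbutanoate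
Conditions: isovaleryl chloride, pyridine, DMAP (cat.), CH2Cl2, 0 °C to rt
Reagents that add atoms: isovaleryl chloride, CC(C)CC(=O)Cl
Why: DMAP-catalysed acylation of the secondary alcohol leaves the C–O bond of the stereocentre untouched, so the configuration is retained.

Step 8
Reactants: 11 (R)-2-[(triethylsilyloxy)methyl]hexa-1,5-dien-3-yl 3-methylbutanoate
Product: 12 (R)-6-methyl-2-[(triethylsilyloxy)methyl]hepta-1,5-dien-3-yl 3-methylbutanoate
Conditions: 2-methyl-2-butene (large excess), second-generation Grubbs catalyst (H2IMes)(PCy3)Cl2Ru=CHPh (5 mol %), CH2Cl2, 40 °C, sealed vessel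
Reagents that add atoms: 2-methyl-2-butene, CC=C(C)C
Why: Olefin cross-metathesis should transfer an isopropylidene unit to the monosubstituted alkene only, because the 1,1-disubstituted alkene flanked by two oxygen-bearing carbons is too hindered to enter the catalytic cycle.

Step 9
Reactants: 4 (Z)-2,5-bis(tert-butyldimethylsilyloxy)-N-hydroxybenzimidoyl chloride; 12 (R)-6-methyl-2-[(triethylsilyloxy)methyl]hepta-1,5-dien-3-yl 3-methylbutanoate
Product: 14 (1R)-1-{3-[2,5-bis(tert-butyldimethylsilyloxy)phenyl]-5-[(triethylsilyloxy)methyl]-4,5-dihydroisoxazol-5-yl}-4-methylpent-3-en-1-yl 3-methylbutanoate (both epimers at ring C5), via nitrile oxide 13 (not isolated)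
Conditions: 4 (1.5 equiv), 12 (1.0 equiv), Et3N (1.6 equiv, syringe pump), CH2Cl2, 0 °C to rt
Reagents that add atoms: none
Why: Triethylamine dehydrochlorinates 4 to nitrile oxide 13, which should add to the 1,1-disubstituted alkene of 12 in a concerted, asynchronous Huisgen (3+2) cycloaddition; the closest known reaction type is the standard nitrile oxide–alkene synthesis of 2-isoxazolines. The five-membered ring is closed by intermolecular cycloaddition, with the C–C bond (nitrile carbon to the terminal CH2, the future furan C2–C3 bond) and the C–O bond (dipole oxygen to the disubstituted carbon, the future C4) made in the same step. The new quaternary centre is not controlled and need not be, since it becomes the sp2 furan C4, and the carbinol centre is not touched by the mild amine base. The step needs regioselectivity, which the 1,1-disubstitution secures on steric and orbital-coefficient grounds (oxygen to the more substituted carbon), and site selectivity over the prenyl alkene, which follows from the far lower dipolarophilicity of trisubstituted alkenes. Slow generation of 13 and its ortho silyloxy group should hold back dimerisation to the furoxan.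

Step 10
Reactants: 14 the isoxazoline of step 9
Product: 16 (4R)-1-[2,5-bis(tert-butyldimethylsilyloxy)phenyl]-3-hydroxy-7-methyl-1-oxo-3-[(triethylsilyloxy)methyl]oct-6-en-4-yl 3-methylbutanoate, via β-hydroxy imine 15 (not isolated)
Conditions: Mo(CO)6 (1.0 equiv), MeCN/H2O (15:1), 80 °C
Reagents that add atoms: water, O
Why: Reductive N–O cleavage of a 2-isoxazoline by molybdenum hexacarbonyl (zerovalent molybdenum) followed by hydrolysis of the β-hydroxy imine is a known route to β-hydroxy ketones and should spare the alkene, the ester and the silyl ethers.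

Step 11
Reactants: 16 the β-hydroxy ketone of step 10
Product: 19 (1R)-1-{5-[2,5-bis(tert-butyldimethylsilyloxy)phenyl]furan-3-yl}-4-methylpent-3-en-1-yl 3-methylbutanoate, via diol ketone 17 (not isolated), via cyclic hemiketal 18 (not isolated)
Conditions: p-TsOH·H2O (0.1 equiv), THF/H2O (20:1), 0 to 40 °C
Reagents that add atoms: none
Why: Acid hydrolysis of the triethylsilyl ether frees the γ-hydroxyl, which closes onto the ketone as a five-membered hemiketal, and acid-catalysed cyclodehydration (loss of two molecules of water, driven by aromatisation) should give the furan, while the acid-stable aryl silyl ethers and the carbinol centre, which lies outside the ring, are not affected.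

Step 12
Reactants: 19 the bis-silylated furan of step 11
Product: 20 (1R)-1-[5-(2,5-dihydroxyphenyl)furan-3-yl]-4-methylpent-3-en-1-yl 3-methylbutanoate
Conditions: n-Bu4NF (2.4 equiv), AcOH (3 equiv), THF, 0 °C, degassed, under argon
Reagents that add atoms: none
Why: Fluoride desilylation of aryl silyl ethers is fast, and the acetic acid buffer should keep the ester from hydrolysis or migration and the hydroquinone from base-promoted air oxidation.

**Compound list**

1 | 2,5-dihydroxybenzaldehyde | O=Cc1cc(O)ccc1O | starting material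
2 | 2,5-bis(tert-butyldimethylsilyloxy)benzaldehyde | O=Cc1cc(O[Si](C)(C)C(C)(C)C)ccc1O[Si](C)(C)C(C)(C)C | intermediate
3 | (E)-2,5-bis(tert-butyldimethylsilyloxy)benzaldehyde oxime | O/N=C/c1cc(O[Si](C)(C)C(C)(C)C)ccc1O[Si](C)(C)C(C)(C)C | intermediate
4 | (Z)-2,5-bis(tert-butyldimethylsilyloxy)-N-hydroxybenzimidoyl chloride | O/N=C(\Cl)c1cc(O[Si](C)(C)C(C)(C)C)ccc1O[Si](C)(C)C(C)(C)C | intermediate
5 | 2-methylenepropane-1,3-diol | C=C(CO)CO | starting material
6 | sodium 2-(hydroxymethyl)prop-2-en-1-olate (not isolated) | [Na+].[O-]CC(=C)CO | intermediate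
7 | 2-[(triethylsilyloxy)methyl]prop-2-en-1-ol | C=C(CO)CO[Si](CC)(CC)CC | intermediate
8 | 2-[(triethylsilyloxy)methyl]prop-2-enal | C=C(C=O)CO[Si](CC)(CC)CC | intermediate
9 | (R)-2-[(triethylsilyloxy)methyl]hexa-1,5-dien-3-yl diisopinocampheylborinate (not isolated) | C=C(CO[Si](CC)(CC)CC)[C@H](OB([C@H]1C[C@H]2C[C@@H]([C@@H]1C)C2(C)C)[C@H]1C[C@H]2C[C@@H]([C@@H]1C)C2(C)C)CC=C | intermediate
10 | (R)-2-[(triethylsilyloxy)methyl]hexa-1,5-dien-3-ol | C=C(CO[Si](CC)(CC)CC)[C@H](O)CC=C | intermediate
11 | (R)-2-[(triethylsilyloxy)methyl]hexa-1,5-dien-3-yl 3-methylbutanoate | C=C(CO[Si](CC)(CC)CC)[C@H](OC(=O)CC(C)C)CC=C | intermediate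
12 | (R)-6-methyl-2-[(triethylsilyloxy)methyl]hepta-1,5-dien-3-yl 3-methylbutanoate | C=C(CO[Si](CC)(CC)CC)[C@H](OC(=O)CC(C)C)CC=C(C)C | intermediate
13 | 2,5-bis(tert-butyldimethylsilyloxy)benzonitrile oxide (not isolated) | [O-][N+]#Cc1cc(O[Si](C)(C)C(C)(C)C)ccc1O[Si](C)(C)C(C)(C)C | intermediate
14 | (1R)-1-{3-[2,5-bis(tert-butyldimethylsilyloxy)phenyl]-5-[(triethylsilyloxy)methyl]-4,5-dihydroisoxazol-5-yl}-4-methylpent-3-en-1-yl 3-methylbutanoate, both epimers at ring C5 | CC(C)=CC[C@@H](OC(=O)CC(C)C)C1(CO[Si](CC)(CC)CC)CC(c2cc(O[Si](C)(C)C(C)(C)C)ccc2O[Si](C)(C)C(C)(C)C)=NO1 | intermediate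
15 | (4R)-1-[2,5-bis(tert-butyldimethylsilyloxy)phenyl]-3-hydroxy-1-imino-7-methyl-3-[(triethylsilyloxy)methyl]oct-6-en-4-yl 3-methylbutanoate (not isolated) | CC(C)=CC[C@@H](OC(=O)CC(C)C)C(O)(CO[Si](CC)(CC)CC)CC(=N)c1cc(O[Si](C)(C)C(C)(C)C)ccc1O[Si](C)(C)C(C)(C)C | intermediate
16 | (4R)-1-[2,5-bis(tert-butyldimethylsilyloxy)phenyl]-3-hydroxy-7-methyl-1-oxo-3-[(triethylsilyloxy)methyl]oct-6-en-4-yl 3-methylbutanoate | CC(C)=CC[C@@H](OC(=O)CC(C)C)C(O)(CO[Si](CC)(CC)CC)CC(=O)c1cc(O[Si](C)(C)C(C)(C)C)ccc1O[Si](C)(C)C(C)(C)C | intermediate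
17 | (4R)-1-[2,5-bis(tert-butyldimethylsilyloxy)phenyl]-3-hydroxy-3-(hydroxymethyl)-7-methyl-1-oxooct-6-en-4-yl 3-methylbutanoate (not isolated) | CC(C)=CC[C@@H](OC(=O)CC(C)C)C(O)(CO)CC(=O)c1cc(O[Si](C)(C)C(C)(C)C)ccc1O[Si](C)(C)C(C)(C)C | intermediate
18 | (1R)-1-{5-[2,5-bis(tert-butyldimethylsilyloxy)phenyl]-3,5-dihydroxytetrahydrofuran-3-yl}-4-methylpent-3-en-1-yl 3-methylbutanoate (not isolated) | CC(C)=CC[C@@H](OC(=O)CC(C)C)C1(O)COC(O)(c2cc(O[Si](C)(C)C(C)(C)C)ccc2O[Si](C)(C)C(C)(C)C)C1 | intermediate
19 | (1R)-1-{5-[2,5-bis(tert-butyldimethylsilyloxy)phenyl]furan-3-yl}-4-methylpent-3-en-1-yl 3-methylbutanoate | CC(C)=CC[C@@H](OC(=O)CC(C)C)c1coc(-c2cc(O[Si](C)(C)C(C)(C)C)ccc2O[Si](C)(C)C(C)(C)C)c1 | intermediate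
20 | (1R)-1-[5-(2,5-dihydroxyphenyl)furan-3-yl]-4-methylpent-3-en-1-yl 3-methylbutanoate | CC(C)=CC[C@@H](OC(=O)CC(C)C)c1coc(-c2cc(O)ccc2O)c1 | target

**Totals**

Total step count: 12.
Longest linear sequence: 9 steps (steps 4 to 12, from 5).

**Steps most likely to fail**

1. Step 9. The alkene of 12 is flanked by two oxygen-bearing carbons, so cycloaddition may be slow enough for the nitrile oxide to dimerise to the furoxan instead.
Fallback: a hydroxyl-directed cycloaddition on the free allylic alcohol, setting out from 10 and returning at 14. Cross-metathesis of 10 with 2-methyl-2-butene and the same ruthenium catalyst should give (R)-6-methyl-2-[(triethylsilyloxy)methyl]hepta-1,5-dien-3-ol F1. Its magnesium alkoxide (EtMgBr, 2 equiv, CH2Cl2, 0 °C) is then treated with 4. Coordination of the nitrile oxide oxygen to the alkoxide magnesium strongly accelerates the addition and delivers oxygen to the carbinol-bearing alkene carbon, giving (1R)-1-{3-[2,5-bis(tert-butyldimethylsilyloxy)phenyl]-5-[(triethylsilyloxy)methyl]-4,5-dihydroisoxazol-5-yl}-4-methylpent-3-en-1-ol F2. Acylation with isovaleryl chloride, pyridine and DMAP then gives 14.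

2. Step 11. The acid needed for a twofold dehydration may ionise the ester-bearing carbon once it becomes furylmethyl-like (racemisation or solvolysis), shift the acyl group to the freed primary hydroxyl, or protonate the prenyl alkene.
Fallback: the tertiary hydroxyl is removed under basic conditions first, setting out from 16 and returning at 19. MsCl and Et3N in CH2Cl2 at 0 °C should convert 16 into the tertiary mesylate F3, which eliminates in the same flask to the enone (4R)-1-[2,5-bis(tert-butyldimethylsilyloxy)phenyl]-7-methyl-1-oxo-3-[(triethylsilyloxy)methyl]octa-2,6-dien-4-yl 3-methylbutanoate F4 as a mixture of alkene isomers. PPTS in wet THF at rt then removes the triethylsilyl group, and the γ-hydroxy enone F5 closes onto the ketone and loses a single molecule of water to give 19. A trace of iodine or ambient light would equilibrate the alkene isomers, so only very mild acid is needed.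

3. Step 10. At 80 °C the β-hydroxy ketone may fragment by retro-aldol cleavage or suffer acyl migration, or the imine may hydrolyse incompletely.
Fallback: the N–O bond is cleaved at low temperature with the hydroxymethyl group already free, so that the aldol is trapped as its hemiketal as it forms; this sets out from 14 and returns at 18. PPTS in MeOH at 0 °C should remove the triethylsilyl group to give the hydroxymethyl isoxazoline F6. SmI2 (divalent samarium, 2.5 equiv) in THF at −78 to 0 °C then cleaves the N–O bond to the β-hydroxy imine F7. Aqueous B(OH)3 hydrolyses F7 to 17, which closes to 18, and the acid of step 11 carries 18 on to 19.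

**Further compounds**

F1 | step 9 | (R)-6-methyl-2-[(triethylsilyloxy)methyl]hepta-1,5-dien-3-ol | C=C(CO[Si](CC)(CC)CC)[C@H](O)CC=C(C)C
F2 | step 9 | (1R)-1-{3-[2,5-bis(tert-butyldimethylsilyloxy)phenyl]-5-[(triethylsilyloxy)methyl]-4,5-dihydroisoxazol-5-yl}-4-methylpent-3-en-1-ol | CC(C)=CC[C@@H](O)C1(CO[Si](CC)(CC)CC)CC(c2cc(O[Si](C)(C)C(C)(C)C)ccc2O[Si](C)(C)C(C)(C)C)=NO1
F3 | step 11 | (4R)-1-[2,5-bis(tert-butyldimethylsilyloxy)phenyl]-3-(methanesulfonyloxy)-7-methyl-1-oxo-3-[(triethylsilyloxy)methyl]oct-6-en-4-yl 3-methylbutanoate | CC(C)=CC[C@@H](OC(=O)CC(C)C)C(OS(C)(=O)=O)(CO[Si](CC)(CC)CC)CC(=O)c1cc(O[Si](C)(C)C(C)(C)C)ccc1O[Si](C)(C)C(C)(C)C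
F4 | step 11 | (4R)-1-[2,5-bis(tert-butyldimethylsilyloxy)phenyl]-7-methyl-1-oxo-3-[(triethylsilyloxy)methyl]octa-2,6-dien-4-yl 3-methylbutanoate, mixture of C2 alkene isomers | CC(C)=CC[C@@H](OC(=O)CC(C)C)C(CO[Si](CC)(CC)CC)=CC(=O)c1cc(O[Si](C)(C)C(C)(C)C)ccc1O[Si](C)(C)C(C)(C)C
F5 | step 11 | (4R)-1-[2,5-bis(tert-butyldimethylsilyloxy)phenyl]-3-(hydroxymethyl)-7-methyl-1-oxoocta-2,6-dien-4-yl 3-methylbutanoate | CC(C)=CC[C@@H](OC(=O)CC(C)C)C(CO)=CC(=O)c1cc(O[Si](C)(C)C(C)(C)C)ccc1O[Si](C)(C)C(C)(C)C
F6 | step 10 | (1R)-1-{3-[2,5-bis(tert-butyldimethylsilyloxy)phenyl]-5-(hydroxymethyl)-4,5-dihydroisoxazol-5-yl}-4-methylpent-3-en-1-yl 3-methylbutanoate | CC(C)=CC[C@@H](OC(=O)CC(C)C)C1(CO)CC(c2cc(O[Si](C)(C)C(C)(C)C)ccc2O[Si](C)(C)C(C)(C)C)=NO1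
F7 | step 10 | (4R)-1-[2,5-bis(tert-butyldimethylsilyloxy)phenyl]-3-hydroxy-3-(hydroxymethyl)-1-imino-7-methyloct-6-en-4-yl 3-methylbutanoate | CC(C)=CC[C@@H](OC(=O)CC(C)C)C(O)(CO)CC(=N)c1cc(O[Si](C)(C)C(C)(C)C)ccc1O[Si](C)(C)C(C)(C)C
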